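The arene is read as a folded tetraketide: the ring carbon that bears the C1 acyl group sits between two C–OH carbons, with C–OMe para to it. The bond from that acyl-bearing carbon to one C–OH carbon is therefore disconnected, leading back to a 4-methoxy-2-pyranone whose C6 carries the 2-oxoalkyl chain (C1–C18, C9 silylated). In one operation Mg(OMe)2 opens the lactone and the methylene between the two ketones closes onto the released ester (Claisen), turning the pyranone ring into the complete benzene ring with the methyl ether already placed. The chain is built from an alkyne–epoxide union, Lindlar reduction and two Wittig olefinations; C9 comes from (R)-trityl glycidyl ether.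

Key step: step 14

Remark: (3-methyloxetan-3-yl)methanol and (triphenylphosphoranylidene)acetaldehyde are taken as purchased materials, the ortho esters 4, 7, 8 and 9 are to be chromatographed on triethylamine-deactivated silica, and the 1,3-dicarbonyl compounds 23 and 24 are drawn in their keto forms.

Step 1
Reactants: 1 hept-6-ynoic acid; 2 (3-methyloxetan-3-yl)methanol
Product: 3 (3-methyloxetan-3-yl)methyl hept-6-ynoate
Conditions: DCC, DMAP (cat.), CH2Cl2, 0 °C → rt
Reagents that add atoms: none
Why: Steglich esterification of an unhindered acid with a primary alcohol under neutral conditions that leave the oxetane and the terminal alkyne untouched.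

Step 2
Reactants: 3 (3-methyloxetan-3-yl)methyl hept-6-ynoate
Product: 4 1-(hex-5-yn-1-yl)-4-methyl-2,6,7-trioxabicyclo[2.2.2]octane
Conditions: BF3·OEt2 (cat.), CH2Cl2, −15 °C → rt; Et3N quench
Reagents that add atoms: none
Why: Lewis-acid-induced rearrangement of an oxetanylmethyl ester to the bicyclic ortho ester (the ester carbonyl oxygen opens the BF3-activated oxetane and the dioxocarbenium ion is trapped by the freed alkoxide), which masks the carboxyl group against the organolithium chemistry of step 3.

Step 3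
Reactants: 4 1-(hex-5-yn-1-yl)-4-methyl-2,6,7-trioxabicyclo[2.2.2]octane; 5 (R)-trityl glycidyl ether
Product: 7 (2R)-9-(4-methyl-2,6,7-trioxabicyclo[2.2.2]octan-1-yl)-1-(trityloxy)non-4-yn-2-ol, via lithium acetylide 6 (not isolated)
Conditions: n-BuLi, THF, −78 °C; BF3·OEt2, −78 °C; then 5, −78 °C; Et3N then H2O
Reagents that add atoms: none
Why: Yamaguchi–Hirao alkynylation, in which the boron-activated acetylide opens the BF3-complexed epoxide by SN2 attack at its unsubstituted CH2, so the C–O bond of the stereocentre is never broken and the (R) configuration of 5 becomes C9 of the target.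

Step 4
Reactants: 7 (2R)-9-(4-methyl-2,6,7-trioxabicyclo[2.2.2]octan-1-yl)-1-(trityloxy)non-4-yn-2-ol
Product: 8 tert-butyldimethyl{[(2R)-9-(4-methyl-2,6,7-trioxabicyclo[2.2.2]octan-1-yl)-1-(trityloxy)non-4-yn-2-yl]oxy}silane
Conditions: TBSCl, imidazole, DMF, rt
Reagents that add atoms: tert-butyldimethylsilyl chloride, CC(C)(C)[Si](C)(C)Cl
Why: Imidazole-promoted silylation of a secondary alcohol under basic conditions that spare the acid-labile ortho ester and trityl ether.

Step 5
Reactants: 8 tert-butyldimethyl{[(2R)-9-(4-methyl-2,6,7-trioxabicyclo[2.2.2]octan-1-yl)-1-(trityloxy)non-4-yn-2-yl]oxy}silane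
Product: 9 tert-butyldimethyl{[(2R,4Z)-9-(4-methyl-2,6,7-trioxabicyclo[2.2.2]octan-1-yl)-1-(trityloxy)non-4-en-2-yl]oxy}silane
Conditions: H2 (1 atm), Pd/CaCO3 poisoned with Pb(OAc)2, quinoline, EtOAc, rt
Reagents that add atoms: none
Why: Lindlar semihydrogenation delivers both hydrogens to one face of the adsorbed alkyne and so should give the Z alkene (C6=C7 of the target), with quinoline holding back over-reduction.

Step 6
Reactants: 9 tert-butyldimethyl{[(2R,4Z)-9-(4-methyl-2,6,7-trioxabicyclo[2.2.2]octan-1-yl)-1-(trityloxy)non-4-en-2-yl]oxy}silane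
Product: 11 methyl (6Z,9R)-9-[(tert-butyldimethylsilyl)oxy]-10-(trityloxy)dec-6-enoate, via dihydroxy ester 10 (not isolated)
Conditions: pyridinium p-toluenesulfonate (cat.), THF/H2O, rt; then K2CO3, MeOH, rt
Reagents that add atoms: water, O; methanol, CO
Why: Mild acid hydrolysis of the ortho ester to its 3-hydroxy-2-(hydroxymethyl)-2-methylpropyl ester followed by base-catalysed transesterification, carried out while O10 is still tritylated so that no free vicinal hydroxyl can trigger a 1,2-silyl shift.

Step 7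
Reactants: 11 methyl (6Z,9R)-9-[(tert-butyldimethylsilyl)oxy]-10-(trityloxy)dec-6-enoate
Product: 12 methyl (6Z,9R)-9-[(tert-butyldimethylsilyl)oxy]-10-hydroxydec-6-enoate
Conditions: (+)-camphor-10-sulfonic acid (cat.), MeOH/CH2Cl2, 0 °C; NaHCO3 quench
Reagents that add atoms: none
Why: Acid-catalysed SN1 methanolysis of the primary trityl ether (the trityl cation is trapped by methanol) is expected to be much faster than cleavage of the hindered secondary silyl ether at 0 °C.

Step 8
Reactants: 12 methyl (6Z,9R)-9-[(tert-butyldimethylsilyl)oxy]-10-hydroxydec-6-enoate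
Product: 13 methyl (6Z,9R)-9-[(tert-butyldimethylsilyl)oxy]-10-oxodec-6-enoate
Conditions: Dess–Martin periodinane, CH2Cl2, 0 °C → rt; used crude
Reagents that add atoms: none
Why: Dess–Martin oxidation of a primary alcohol under non-basic conditions, chosen so that the α-silyloxy aldehyde is formed without epimerisation at C9.

Step 9
Reactants: 13 methyl (6Z,9R)-9-[(tert-butyldimethylsilyl)oxy]-10-oxodec-6-enoate; 14 (triphenylphosphoranylidene)acetaldehyde
Product: 15 methyl (6Z,9R,10E)-9-[(tert-butyldimethylsilyl)oxy]-12-oxododeca-6,10-dienoate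
Conditions: toluene, 60 °C
Reagents that add atoms: none
Why: Wittig olefination with a stabilised formyl ylide, whose reversible addition leads to the E enal (C10=C11) and whose low basicity should leave the C9 stereocentre intact.

Step 10
Reactants: 16 (Z)-hex-3-en-1-ol
Product: 17 (Z)-1-iodohex-3-ene
Conditions: I2, PPh3, imidazole, CH2Cl2, 0 °C → rt
Reagents that add atoms: iodine, II
Why: Appel-type iodination through an alkoxyphosphonium iodide and SN2 displacement at the primary carbon, which does not touch the Z alkene.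

Step 11
Reactants: 17 (Z)-1-iodohex-3-ene
Product: 18 [(Z)-hex-3-en-1-yl]triphenylphosphonium iodide
Conditions: PPh3, MeCN, reflux
Reagents that add atoms: triphenylphosphine, c1ccc(cc1)P(c1ccccc1)c1ccccc1
Why: SN2 quaternisation of triphenylphosphine by an unhindered primary iodide.

Step 12
Reactants: 18 [(Z)-hex-3-en-1-yl]triphenylphosphonium iodide; 15 methyl (6Z,9R,10E)-9-[(tert-butyldimethylsilyl)oxy]-12-oxododeca-6,10-dienoate
Product: 20 methyl (6Z,9R,10E,12Z,15Z)-9-[(tert-butyldimethylsilyl)oxy]octadeca-6,10,12,15-tetraenoate, via phosphorus ylide 19 (not isolated)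
Conditions: NaN(SiMe3)2, THF, −78 → 0 °C; then 15, −78 → −20 °C
Reagents that add atoms: none
Why: Wittig olefination with a non-stabilised ylide under lithium-free conditions, where kinetic formation of the cis-oxaphosphetane should give the Z alkene (C12=C13) by 1,2-addition to the enal while the methyl ester is inert at low temperature.

Step 13
Reactants: 20 methyl (6Z,9R,10E,12Z,15Z)-9-[(tert-butyldimethylsilyl)oxy]octadeca-6,10,12,15-tetraenoate; 21 4-methoxy-6-methyl-2H-pyran-2-one
Product: 23 6-[(7Z,10R,11E,13Z,16Z)-10-[(tert-butyldimethylsilyl)oxy]-2-oxononadeca-7,11,13,16-tetraen-1-yl]-4-methoxy-2H-pyran-2-one, via lithiated pyranone 22 (not isolated)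
Conditions: LiN(i-Pr)2 (2.3 equiv), 21 (2.3 equiv), THF, −78 °C; then 20, −78 → −20 °C; aq. NH4Cl
Reagents that add atoms: none
Why: Crossed Claisen acylation of the vinylogous ester carbanion formed at the C6 methyl group of the pyranone, run with a second equivalent of carbanion to take up the acidic proton of the β-keto product and so protect it from further attack.

Step 14
Reactants: 23 6-[(7Z,10R,11E,13Z,16Z)-10-[(tert-butyldimethylsilyl)oxy]-2-oxononadeca-7,11,13,16-tetraen-1-yl]-4-methoxy-2H-pyran-2-one
Product: 25 (6Z,9R,10E,12Z,15Z)-9-[(tert-butyldimethylsilyl)oxy]-1-(2,6-dihydroxy-4-methoxyphenyl)octadeca-6,10,12,15-tetraen-1-one, via ring-opened triketo methyl ester 24 (not isolated)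
Conditions: Mg(OMe)2 (excess), MeOH/THF, rt → 60 °C; then cold dilute aq. HCl to pH 4
Reagents that add atoms: none
Why: Methoxide from Mg(OMe)2 adds to the lactone carbonyl C2 of the pyranone and the C2–O1 bond breaks, which gives the open-chain methyl (E)-3-methoxy-5,7-dioxo-2-enoate 24 held as the magnesium chelate of its 1,3-diketone. The chelated carbon between the two ketones (the former CH2 on C6) then attacks the ester carbonyl, methoxide leaves and the cyclohexadienone enolises to the arene, so the ring oxygen O1 is exchanged for this carbon and the new bond joins the acyl-bearing carbon to a C–OH carbon. The closest known reaction type is the Claisen (Dieckmann-like) mode of polyketide cyclisation, documented for the Mg(OMe)2 recyclisation of 6-(2-oxoalkyl)-4-oxygenated 2-pyranones to acylphloroglucinols. The benzene ring closes in a 6-exo-trig fashion, the enolate carbon attacking an ester C=O whose oxygen lies outside the new ring. No stereocentre is formed and C9 is remote from the reacting atoms. The step needs Claisen closure to win over aldol closure to a resorcylate: magnesium chelation makes the central diketone carbon the nucleophile, the ester α-carbon is vinylic and cannot be enolised directly, the E enol ether inherited from the ring holds ester and diketone on the same side, and the C4 methoxy group is carried unchanged to the position para to the acyl group.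

Step 15
Reactants: 25 (6Z,9R,10E,12Z,15Z)-9-[(tert-butyldimethylsilyl)oxy]-1-(2,6-dihydroxy-4-methoxyphenyl)octadeca-6,10,12,15-tetraen-1-one
Product: 26 (6Z,9R,10E,12Z,15Z)-1-(2,6-dihydroxy-4-methoxyphenyl)-9-hydroxyoctadeca-6,10,12,15-tetraen-1-one
Conditions: n-Bu4NF, AcOH, THF, 0 °C → rt
Reagents that add atoms: none
Why: Fluoride-induced desilylation at silicon (the C9–O bond is not broken, so the configuration is retained), buffered with acetic acid so that neither strong base nor acid meets the skipped polyene and the ionisable dienyl carbinol.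

Compound list

1 | hept-6-ynoic acid | C#CCCCCC(=O)O | starting material
2 | (3-methyloxetan-3-yl)methanol | CC1(CO)COC1 | starting material
3 | (3-methyloxetan-3-yl)methyl hept-6-ynoate | C#CCCCCC(=O)OCC1(C)COC1 | intermediate
4 | 1-(hex-5-yn-1-yl)-4-methyl-2,6,7-trioxabicyclo[2.2.2]octane | C#CCCCCC12OCC(C)(CO1)CO2 | intermediate
5 | (R)-trityl glycidyl ether | C(OC(c1ccccc1)(c1ccccc1)c1ccccc1)[C@@H]1OC1 | starting material
6 | lithium acetylide of 4, [6-(4-methyl-2,6,7-trioxabicyclo[2.2.2]octan-1-yl)hex-1-yn-1-yl]lithium | [Li]C#CCCCCC12OCC(C)(CO1)CO2 | intermediate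
7 | (2R)-9-(4-methyl-2,6,7-trioxabicyclo[2.2.2]octan-1-yl)-1-(trityloxy)non-4-yn-2-ol | C(c1ccccc1)(c1ccccc1)(c1ccccc1)OC[C@H](O)CC#CCCCCC12OCC(C)(CO1)CO2 | intermediate
8 | tert-butyldimethyl{[(2R)-9-(4-methyl-2,6,7-trioxabicyclo[2.2.2]octan-1-yl)-1-(trityloxy)non-4-yn-2-yl]oxy}silane | C(c1ccccc1)(c1ccccc1)(c1ccccc1)OC[C@H](O[Si](C)(C)C(C)(C)C)CC#CCCCCC12OCC(C)(CO1)CO2 | intermediate
9 | tert-butyldimethyl{[(2R,4Z)-9-(4-methyl-2,6,7-trioxabicyclo[2.2.2]octan-1-yl)-1-(trityloxy)non-4-en-2-yl]oxy}silane | C(c1ccccc1)(c1ccccc1)(c1ccccc1)OC[C@H](O[Si](C)(C)C(C)(C)C)C/C=C\CCCCC12OCC(C)(CO1)CO2 | intermediate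
10 | 3-hydroxy-2-(hydroxymethyl)-2-methylpropyl (6Z,9R)-9-[(tert-butyldimethylsilyl)oxy]-10-(trityloxy)dec-6-enoate | C(c1ccccc1)(c1ccccc1)(c1ccccc1)OC[C@H](O[Si](C)(C)C(C)(C)C)C/C=C\CCCCC(=O)OCC(C)(CO)CO | intermediate
11 | methyl (6Z,9R)-9-[(tert-butyldimethylsilyl)oxy]-10-(trityloxy)dec-6-enoate | C(c1ccccc1)(c1ccccc1)(c1ccccc1)OC[C@H](O[Si](C)(C)C(C)(C)C)C/C=C\CCCCC(=O)OC | intermediate
12 | methyl (6Z,9R)-9-[(tert-butyldimethylsilyl)oxy]-10-hydroxydec-6-enoate | OC[C@H](O[Si](C)(C)C(C)(C)C)C/C=C\CCCCC(=O)OC | intermediate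
13 | methyl (6Z,9R)-9-[(tert-butyldimethylsilyl)oxy]-10-oxodec-6-enoate | O=C[C@H](O[Si](C)(C)C(C)(C)C)C/C=C\CCCCC(=O)OC | intermediate
14 | (triphenylphosphoranylidene)acetaldehyde | O=CC=P(c1ccccc1)(c1ccccc1)c1ccccc1 | starting material
15 | methyl (6Z,9R,10E)-9-[(tert-butyldimethylsilyl)oxy]-12-oxododeca-6,10-dienoate | O=C/C=C/[C@H](O[Si](C)(C)C(C)(C)C)C/C=C\CCCCC(=O)OC | intermediate
16 | (Z)-hex-3-en-1-ol | CC/C=C\CCO | starting material
17 | (Z)-1-iodohex-3-ene | CC/C=C\CCI | intermediate
18 | [(Z)-hex-3-en-1-yl]triphenylphosphonium iodide | CC/C=C\CC[P+](c1ccccc1)(c1ccccc1)c1ccccc1.[I-] | intermediate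
19 | [(Z)-hex-3-en-1-ylidene]triphenylphosphorane | CC/C=C\CC=P(c1ccccc1)(c1ccccc1)c1ccccc1 | intermediate
20 | methyl (6Z,9R,10E,12Z,15Z)-9-[(tert-butyldimethylsilyl)oxy]octadeca-6,10,12,15-tetraenoate | CC/C=C\C/C=C\C=C\[C@H](O[Si](C)(C)C(C)(C)C)C/C=C\CCCCC(=O)OC | intermediate
21 | 4-methoxy-6-methyl-2H-pyran-2-one | COc1cc(C)oc(=O)c1 | starting material
22 | [(4-methoxy-2-oxo-2H-pyran-6-yl)methyl]lithium | [Li]Cc1cc(OC)cc(=O)o1 | intermediate
23 | 6-[(7Z,10R,11E,13Z,16Z)-10-[(tert-butyldimethylsilyl)oxy]-2-oxononadeca-7,11,13,16-tetraen-1-yl]-4-methoxy-2H-pyran-2-one | CC/C=C\C/C=C\C=C\[C@H](O[Si](C)(C)C(C)(C)C)C/C=C\CCCCC(=O)Cc1cc(OC)cc(=O)o1 | intermediate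
24 | methyl (2E,12Z,15R,16E,18Z,21Z)-15-[(tert-butyldimethylsilyl)oxy]-3-methoxy-5,7-dioxotetracosa-2,12,16,18,21-pentaenoate | CC/C=C\C/C=C\C=C\[C@H](O[Si](C)(C)C(C)(C)C)C/C=C\CCCCC(=O)CC(=O)C/C(OC)=C\C(=O)OC | intermediate
25 | (6Z,9R,10E,12Z,15Z)-9-[(tert-butyldimethylsilyl)oxy]-1-(2,6-dihydroxy-4-methoxyphenyl)octadeca-6,10,12,15-tetraen-1-one | CC/C=C\C/C=C\C=C\[C@H](O[Si](C)(C)C(C)(C)C)C/C=C\CCCCC(=O)c1c(O)cc(OC)cc1O | intermediate
26 | (6Z,9R,10E,12Z,15Z)-1-(2,6-dihydroxy-4-methoxyphenyl)-9-hydroxyoctadeca-6,10,12,15-tetraen-1-one | CC/C=C\C/C=C\C=C\[C@H](O)C/C=C\CCCCC(=O)c1c(O)cc(OC)cc1O | target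

Total step count: 15. Longest linear sequence: 13 steps (steps 1–9 and 12–15, from hept-6-ynoic acid); steps 10 and 11 form the two-step side branch to the phosphonium salt.

Steps most likely to fail

1. Step 14. The ring-opened intermediate may close in the aldol sense (ester-side carbon onto the chain ketone, towards a resorcylate), may stop after lactone methanolysis, or its 1,3-diketone may be cleaved by methoxide in a retro-Claisen reaction. The fallback forms the aryl–acyl bond directly, sets out from 20 and comes back at 25: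
   - Ester 20 should be converted with N,O-dimethylhydroxylamine hydrochloride and i-PrMgCl (THF, −20 °C) into the N-methoxy-N-methylamide F1.
   - Purchased 5-methoxybenzene-1,3-diol should give, with chloromethyl methyl ether and i-Pr2NEt, 1-methoxy-3,5-bis(methoxymethoxy)benzene F2.
   - n-BuLi (THF, 0 °C) should metalate F2 between its two acetal oxygens to the aryllithium F3.
   - Addition of F3 to F1 at −78 °C should give the bis(methoxymethyl)-protected aryl ketone F4 once the chelated adduct collapses on work-up.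
   - The two aryl acetals would be removed under non-protic, buffered conditions (Me3SiOTf, 2,2'-bipyridyl, CH2Cl2, 0 °C) that spare the C9 silyl ether, through the bis(trimethylsilyl) aryl ether F5, which is hydrolysed on aqueous work-up to 25.

2. Step 13. Proton transfer to the pyranone carbanion may outrun acyl transfer, metalation at C3 of the pyranone may compete with metalation of the methyl group, and the carbanion may add to unreacted pyranone. The fallback replaces the ester acylation by aldol addition and oxidation, sets out from 20 and comes back at 23: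
   - i-Bu2AlH (one equivalent, CH2Cl2, −78 °C) should reduce ester 20 to the aldehyde F6.
   - The lithiated pyranone 22 should add to F6 at −78 °C to give the β-hydroxyalkyl pyranone F7 as a mixture of carbinol epimers.
   - Dess–Martin oxidation of F7 should give 23.

3. Step 7. The acid may also cleave the neighbouring secondary silyl ether, or the silyl group may shift to the freed primary oxygen. The fallback gives up selectivity at this stage and regains it by a primary-versus-secondary desilylation, sets out from 11 and comes back at 12: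
   - p-Toluenesulfonic acid in methanol at rt should remove both the trityl and the silyl group and give the diol F8.
   - Excess TBSCl with imidazole in DMF should give the bis(silyl) ether F9.
   - HF·pyridine in pyridine/THF at 0 °C should cleave only the primary silyl ether and return 12.

Further compounds

F1 | step 14 | (6Z,9R,10E,12Z,15Z)-9-[(tert-butyldimethylsilyl)oxy]-N-methoxy-N-methyloctadeca-6,10,12,15-tetraenamide | CC/C=C\C/C=C\C=C\[C@H](O[Si](C)(C)C(C)(C)C)C/C=C\CCCCC(=O)N(C)OC
F2 | step 14 | 1-methoxy-3,5-bis(methoxymethoxy)benzene | COCOc1cc(OC)cc(OCOC)c1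
F3 | step 14 | [4-methoxy-2,6-bis(methoxymethoxy)phenyl]lithium | [Li]c1c(OCOC)cc(OC)cc1OCOC
F4 | step 14 | (6Z,9R,10E,12Z,15Z)-9-[(tert-butyldimethylsilyl)oxy]-1-[4-methoxy-2,6-bis(methoxymethoxy)phenyl]octadeca-6,10,12,15-tetraen-1-one | CC/C=C\C/C=C\C=C\[C@H](O[Si](C)(C)C(C)(C)C)C/C=C\CCCCC(=O)c1c(OCOC)cc(OC)cc1OCOC
F5 | step 14 | (6Z,9R,10E,12Z,15Z)-9-[(tert-butyldimethylsilyl)oxy]-1-[4-methoxy-2,6-bis(trimethylsilyloxy)phenyl]octadeca-6,10,12,15-tetraen-1-one | CC/C=C\C/C=C\C=C\[C@H](O[Si](C)(C)C(C)(C)C)C/C=C\CCCCC(=O)c1c(O[Si](C)(C)C)cc(OC)cc1O[Si](C)(C)C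
F6 | step 13 | (6Z,9R,10E,12Z,15Z)-9-[(tert-butyldimethylsilyl)oxy]octadeca-6,10,12,15-tetraenal | CC/C=C\C/C=C\C=C\[C@H](O[Si](C)(C)C(C)(C)C)C/C=C\CCCCC=O
F7 | step 13 | 6-[(7Z,10R,11E,13Z,16Z)-10-[(tert-butyldimethylsilyl)oxy]-2-hydroxynonadeca-7,11,13,16-tetraen-1-yl]-4-methoxy-2H-pyran-2-one (both C2 carbinol epimers) | CC/C=C\C/C=C\C=C\[C@H](O[Si](C)(C)C(C)(C)C)C/C=C\CCCCC(O)Cc1cc(OC)cc(=O)o1
F8 | step 7 | methyl (6Z,9R)-9,10-dihydroxydec-6-enoate | OC[C@H](O)C/C=C\CCCCC(=O)OC
F9 | step 7 | methyl (6Z,9R)-9,10-bis[(tert-butyldimethylsilyl)oxy]dec-6-enoate | CC(C)(C)[Si](C)(C)OC[C@H](O[Si](C)(C)C(C)(C)C)C/C=C\CCCCC(=O)OC
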